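**Plan**

- Numbering follows the germacranolide skeleton: ring C1–C10, C11(=C13)–C12 on C7, C14 on C10, C15 on C4.
- Retrosynthesis cuts the lactone back to a 6,12-diol, then the ring bond C3–C4, then C7–C8 (aldol), then C1–C2 and C9–C10 of the east piece.
- Enabling feature: C3 is a primary ring methylene bonded to C4, the methyl-bearing carbon of the Z-C4=C5 alkene of the ten-membered ring. C3 can therefore arrive as a radical from the one-carbon-longer acid and C4 as an alkenyl iodide.
- Forward: an east epoxy aldehyde (C1–C3, C8–C10, C14) and a west Z-iodoenone (C4–C7, C11–C13, C15) are joined at C7–C8. C6 is then reduced, the ten-membered ring is closed at C3–C4, and the lactone ring is made last by oxidation.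
- Stereochemistry: C1/C10 from Sharpless epoxidation of a Z-allylic alcohol whose geometry comes from an anti-carbomagnesiation; C7/C8 from a reagent-controlled anti boron aldol; C6 from the Evans–Tishchenko 1,3-anti reduction; Z-C4=C5 from anti hydroiodination of an ynone.

Key step: step 15

Assumption: the bromoborane made from (+)-menthone is taken to send the (E)-enol borinate to the Si face of the aldehyde; if the sense is the opposite, the reagent from (−)-menthone is used and nothing else changes.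

Abbreviations: TBS = tert-butyldimethylsilyl, TES = triethylsilyl, TBDPS = tert-butyldiphenylsilyl. In the open-chain names, oxirane C2/C3 are C1/C10 and heptenyl C1–C7 are C9, C8, C7, C6, C5, C4, C15.

**East fragment**

Step 1
Reactants: 1 prop-2-yn-1-ol; 2 allylmagnesium bromide
Product: 4 (2Z)-2-(iodomethylidene)pent-4-en-1-ol, via alkenylmagnesium alkoxide 3 (not isolated)
Conditions: 2 (2.5 equiv), CuI (10 mol%), Et2O, 0 °C to rt; then I2, −40 to 0 °C
Reagents that add atoms: iodine, II
Why: Copper-catalysed anti-carbomagnesiation of the propargylic alkoxide puts the allyl group on the internal carbon and magnesium on the terminal carbon cis to the CH2O group through a five-membered chelate, and iodinolysis with retention gives the Z-iodoalkene that fixes the later C1=C10 geometry.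

Step 2
Reactants: 4 (2Z)-2-(iodomethylidene)pent-4-en-1-ol; 5 methyl 3-iodopropanoate
Product: 7 methyl (4Z)-5-(hydroxymethyl)octa-4,7-dienoate, via alkylzinc iodide 6 (not isolated)
Conditions: 5, Zn dust (activated with Me3SiCl and BrCH2CH2Br), THF, 40 °C; then 4, Pd(PPh3)4 (5 mol%), THF, rt to 45 °C
Reagents that add atoms: none
Why: Negishi coupling of the ester-bearing alkylzinc iodide with the alkenyl iodide goes with retention at the sp2 carbon, so the propanoate chain (C2, C3) ends up cis to the hydroxymethyl group (C14), as the epoxide needs.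

Step 3
Reactants: 7 methyl (4Z)-5-(hydroxymethyl)octa-4,7-dienoate
Product: 8 methyl 3-[(2R,3S)-3-(hydroxymethyl)-3-(prop-2-en-1-yl)oxiran-2-yl]propanoate
Conditions: Ti(OiPr)4 (10 mol%), diisopropyl L-(+)-tartrate (12 mol%), tBuOOH, 4 Å molecular sieves, CH2Cl2, −20 °C
Reagents that add atoms: tert-butyl hydroperoxide, CC(C)(C)OO
Why: Sharpless asymmetric epoxidation of the 2,3-disubstituted Z-allylic alcohol with the L-(+)-tartrate catalyst should deliver oxygen to the face that gives C1 (R) and C10 (S), and the terminal alkene, having no allylic hydroxyl, is left alone.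

Step 4
Reactants: 8 methyl 3-[(2R,3S)-3-(hydroxymethyl)-3-(prop-2-en-1-yl)oxiran-2-yl]propanoate
Product: 9 methyl 3-[(2R,3S)-3-(TBDPS-oxymethyl)-3-(prop-2-en-1-yl)oxiran-2-yl]propanoate
Conditions: TBDPSCl, imidazole, CH2Cl2, 0 °C to rt
Reagents that add atoms: tert-butyl(chloro)diphenylsilane, CC(C)(C)[Si](Cl)(c1ccccc1)c1ccccc1
Why: Silylation of the primary alcohol; the acid-stable TBDPS ether is chosen so that O14 outlasts the acidic fluoride step that later frees O6 and O12.

Step 5
Reactants: 9 methyl 3-[(2R,3S)-3-(TBDPS-oxymethyl)-3-(prop-2-en-1-yl)oxiran-2-yl]propanoate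
Product: 10 methyl 3-[(2R,3S)-3-(TBDPS-oxymethyl)-3-(2-oxoethyl)oxiran-2-yl]propanoate
Conditions: O3, CH2Cl2, −78 °C; PPh3, −78 °C to rt; crude aldehyde used at once in step 11
Reagents that add atoms: ozone, [O-][O+]=O
Why: Ozonolysis with reductive work-up cleaves the only alkene left and frees the C8 aldehyde under neutral conditions, which the base-sensitive β,γ-epoxy aldehyde needs.

**West fragment**

Step 6
Reactants: 11 monomethyl itaconate (4-methoxy-2-methylidene-4-oxobutanoic acid)
Product: 12 methyl 3-(hydroxymethyl)but-3-enoate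
Conditions: BH3·SMe2, THF, −10 to 10 °C; MeOH quench; product kept cold and silylated directly
Reagents that add atoms: none
Why: Borane reduces the carboxylic acid through its acyloxyborane much faster than the ester or the electron-poor alkene (chemoselective borane reduction), giving the C12 alcohol.

Step 7
Reactants: 12 methyl 3-(hydroxymethyl)but-3-enoate
Product: 13 methyl 3-(TBS-oxymethyl)but-3-enoate
Conditions: TBSCl, imidazole, CH2Cl2, 0 °C
Reagents that add atoms: tert-butyl(chloro)dimethylsilane, CC(C)(C)[Si](C)(C)Cl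
Why: Silylation blocks lactonisation of the γ-hydroxy ester and installs the O12 mask that hides the future lactone carbonyl from the radical step.

Step 8
Reactants: 13 methyl 3-(TBS-oxymethyl)but-3-enoate
Product: 14 3-(TBS-oxymethyl)-N-methoxy-N-methylbut-3-enamide
Conditions: MeNHOMe·HCl, iPrMgCl, THF, −20 °C
Reagents that add atoms: N,O-dimethylhydroxylamine hydrochloride, CNOC.Cl
Why: The magnesium amide of N,O-dimethylhydroxylamine aminolyses the ester directly to the Weinreb amide at low temperature, before the β,γ-alkene can move into conjugation.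

Step 9
Reactants: 14 3-(TBS-oxymethyl)-N-methoxy-N-methylbut-3-enamide; 15 1-propynylmagnesium bromide
Product: 16 2-(TBS-oxymethyl)hept-1-en-5-yn-4-one
Conditions: THF, 0 °C; aq. NH4Cl
Reagents that add atoms: none
Why: Weinreb ketone synthesis: the chelated tetrahedral adduct stops at single addition and releases the ynone only on work-up, and the weakly basic alkynyl Grignard does not enolise the amide.

Step 10
Reactants: 16 2-(TBS-oxymethyl)hept-1-en-5-yn-4-one
Product: 17 (5Z)-2-(TBS-oxymethyl)-6-iodohepta-1,5-dien-4-one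
Conditions: LiI, AcOH (2 equiv), MeCN, rt, dark
Reagents that add atoms: lithium iodide, [Li+].[I-]
Why: Conjugate addition of iodide to the ynone and protonation of the allenolate anti to iodine (hydroiodination) gives the Z-β-iodoenone under kinetic control, which fixes the C4=C5 geometry, and the dilute acid spares the TBS ether.

**Fragment union and ring closure**

Step 11
Reactants: 17 (5Z)-2-(TBS-oxymethyl)-6-iodohepta-1,5-dien-4-one; 10 methyl 3-[(2R,3S)-3-(TBDPS-oxymethyl)-3-(2-oxoethyl)oxiran-2-yl]propanoate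
Product: 19 (7R,8R)-anti-aldol adduct methyl 3-[(2R,3S)-3-(TBDPS-oxymethyl)-3-{(2R,3R,5Z)-2-hydroxy-6-iodo-4-oxo-3-[3-(TBS-oxy)prop-1-en-2-yl]hept-5-en-1-yl}oxiran-2-yl]propanoate, via enol borinate 18 (not isolated)
Conditions: bis{[(1R,2R,5S)-2-isopropyl-5-methylcyclohexyl]methyl}boron bromide, Et3N, Et2O, −78 °C; then 10, −78 to −30 °C; pH 7 buffer/MeOH, diethanolamine work-up
Reagents that add atoms: none
Why: The bromoborane and Et3N give the (E)-enol borinate, whose Zimmerman–Traxler chair leads to the 7,8-anti adduct (boron aldol reaction), and the menthone-derived ligands on boron, not the remote C10 centre, select the Si face of the aldehyde and so set C7 and C8 as (7R,8R).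

Step 12
Reactants: 19 (7R,8R)-anti-aldol adduct; 20 isobutyraldehyde
Product: 22 methyl 3-[(2R,3S)-3-(TBDPS-oxymethyl)-3-{(2R,3S,4S,5Z)-4-hydroxy-6-iodo-2-(2-methylpropanoyloxy)-3-[3-(TBS-oxy)prop-1-en-2-yl]hept-5-en-1-yl}oxiran-2-yl]propanoate, via samarium-bound hemiacetal 21 (not isolated)
Conditions: SmI2 (0.3 equiv), 20 (8 equiv), THF, −10 °C, dark
Reagents that add atoms: none
Why: Evans–Tishchenko reaction: trivalent samarium, formed from SmI2 and the aldehyde, holds the C8 hemiacetal and the C6 ketone in a chair-like array, and intramolecular hydride transfer sets C6 anti to C8 while leaving the isobutyrate on O8 and the hydroxyl on C6 in a single step.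

Step 13
Reactants: 22 C6 alcohol C8 isobutyrate
Product: 23 methyl 3-[(2R,3S)-3-(TBDPS-oxymethyl)-3-{(2R,3R,4S,5Z)-6-iodo-2-(2-methylpropanoyloxy)-3-[3-(TBS-oxy)prop-1-en-2-yl]-4-(TES-oxy)hept-5-en-1-yl}oxiran-2-yl]propanoate
Conditions: TESCl, imidazole, DMF, 0 °C
Reagents that add atoms: chlorotriethylsilane, CC[Si](Cl)(CC)CC
Why: Silylation of the only free hydroxyl; the labile TES group on O6 blocks acyl migration from O8 and can later be removed together with the O12 TBS group while the O14 TBDPS group stays.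

Step 14
Reactants: 23 tris-silyl methyl ester
Product: 25 1,3-dioxo-1,3-dihydro-2H-isoindol-2-yl 3-[(2R,3S)-3-(TBDPS-oxymethyl)-3-{(2R,3R,4S,5Z)-6-iodo-2-(2-methylpropanoyloxy)-3-[3-(TBS-oxy)prop-1-en-2-yl]-4-(TES-oxy)hept-5-en-1-yl}oxiran-2-yl]propanoate, via carboxylic acid 24 (not isolated)
Conditions: Me3SnOH, ClCH2CH2Cl, 60 °C; brief cold aq. KHSO4 wash; then N-hydroxyphthalimide, N,N′-diisopropylcarbodiimide, 4-(dimethylamino)pyridine (cat.), CH2Cl2, 0 °C
Reagents that add atoms: N-hydroxyphthalimide, O=C1c2ccccc2C(=O)N1O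
Why: Me3SnOH cleaves the unhindered methyl ester in preference to the α-branched isobutyrate on the crowded secondary C8 oxygen, and immediate Steglich-type esterification turns the γ,δ-epoxy acid into the redox-active ester before it can open its own epoxide.

Step 15
Reactants: 25 redox-active ester with Z-alkenyl iodide
Product: 26 (1R,4Z,6R,7R,8R,10S)-7-[3-(TBS-oxy)prop-1-en-2-yl]-10-(TBDPS-oxymethyl)-4-methyl-6-(TES-oxy)-11-oxabicyclo[8.1.0]undec-4-en-8-yl 2-methylpropanoate
Conditions: NiCl2·6H2O (0.3 equiv), 2,2′-bipyridine (0.35 equiv), AgNO3 (0.3 equiv), DMF, rt, Mg anode, reticulated vitreous carbon cathode, constant current; 25 added by syringe pump to about 2 mM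
Reagents that add atoms: none
Why: Proposed new method: cathodic electron transfer fragments the phthalimide ester to carbon dioxide, phthalimide anion and the primary C3 radical, while low-valent bipyridine–nickel has inserted into the C4–iodine bond with retention; capture of the radical at nickel and reductive elimination form C3–C4. The closest known reaction type is the intermolecular nickel-electrocatalytic decarboxylative alkenylation of redox-active esters with alkenyl halides, a reductive cross-electrophile coupling. The ten-membered carbocycle is closed end to end by reductive elimination from an eleven-membered nickelacycle, not by radical addition to a π bond. No stereocentre is formed: C1, C6, C7, C8 and C10 are carried through unchanged and the Z geometry of C4=C5 is kept because oxidative addition and reductive elimination at the sp2 carbon are stereoretentive. The step needs ring closure to outrun hydrogen abstraction, dimerisation and reduction of the iodide; slow addition at high dilution keeps the radical concentration low, and the trans-substituted epoxide, the Z-alkene and the crowded C6–C8 segment act as turn elements that bring C3 near C4. The radical sits two carbons from the epoxide, so oxiranylcarbinyl opening is not possible, and the future methylene lactone is present only as an allylic silyl ether, so no radical acceptor is in reach.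

**Endgame**

Step 16
Reactants: 26 tris-silyl epoxy-cyclodecene isobutyrate
Product: 27 (1R,4Z,6R,7S,8R,10S)-10-(TBDPS-oxymethyl)-6-hydroxy-7-(3-hydroxyprop-1-en-2-yl)-4-methyl-11-oxabicyclo[8.1.0]undec-4-en-8-yl 2-methylpropanoate
Conditions: HF·pyridine, pyridine, THF, 0 °C
Reagents that add atoms: none
Why: Buffered HF·pyridine cleaves the secondary TES and primary allylic TBS ethers much faster than the acid-stable TBDPS ether (fluoride desilylation), so O6 and O12 are freed without base that could move the isobutyrate to O6, and O14 stays masked.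

Step 17
Reactants: 27 6,12-diol
Product: 30 (1R,4Z,6R,7R,8R,10S)-1,10-epoxy-8-(2-methylpropanoyloxy)-14-(TBDPS-oxy)germacra-4,11(13)-dien-12,6-olide, via hydroxy enal 28 (not isolated), via lactol 29 (not isolated)
Conditions: 2,2,6,6-tetramethylpiperidin-1-oxyl (20 mol%), PhI(OAc)2, CH2Cl2, rt
Reagents that add atoms: none
Why: Oxidative lactonisation of a 1,4-diol: the oxoammonium oxidant takes the primary allylic C12 alcohol to the enal far faster than it touches the secondary C6 alcohol, the C6 hydroxyl closes the five-membered lactol, and a second oxidation gives the α-methylene γ-lactone.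

Step 18
Reactants: 30 O14-TBDPS lactone
Product: 31 (1R,4Z,6R,7R,8R,10S)-1,10-epoxy-14-hydroxy-8-(2-methylpropanoyloxy)germacra-4,11(13)-dien-12,6-olide (CNP0247143.1)
Conditions: Bu4NF, AcOH (1:1), THF, 0 °C to rt
Reagents that add atoms: none
Why: Fluoride desilylation buffered with AcOH removes the last silyl ether without the free alkoxide that could trigger Payne rearrangement of the epoxy alcohol or add to the methylene lactone.

**Compound list**

1 | prop-2-yn-1-ol | C#CCO | starting material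
2 | allylmagnesium bromide | C=CC[Mg]Br | starting material
3 | bromomagnesium (2Z)-2-[(bromomagnesio)methylidene]pent-4-en-1-olate (formed in the flask) | C=CC/C(=C/[Mg]Br)CO[Mg]Br | intermediate
4 | (2Z)-2-(iodomethylidene)pent-4-en-1-ol | C=CC/C(=C/I)CO | intermediate
5 | methyl 3-iodopropanoate | COC(=O)CCI | starting material
6 | (3-methoxy-3-oxopropyl)zinc iodide (formed in the flask) | COC(=O)CC[Zn]I | intermediate
7 | methyl (4Z)-5-(hydroxymethyl)octa-4,7-dienoate | C=CC/C(=C/CCC(=O)OC)CO | intermediate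
8 | methyl 3-[(2R,3S)-3-(hydroxymethyl)-3-(prop-2-en-1-yl)oxiran-2-yl]propanoate | COC(=O)CC[C@H]1O[C@]1(CO)CC=C | intermediate
9 | methyl 3-[(2R,3S)-3-(TBDPS-oxymethyl)-3-(prop-2-en-1-yl)oxiran-2-yl]propanoate | COC(=O)CC[C@H]1O[C@]1(CO[Si](c2ccccc2)(c2ccccc2)C(C)(C)C)CC=C | intermediate
10 | methyl 3-[(2R,3S)-3-(TBDPS-oxymethyl)-3-(2-oxoethyl)oxiran-2-yl]propanoate | COC(=O)CC[C@H]1O[C@]1(CO[Si](c2ccccc2)(c2ccccc2)C(C)(C)C)CC=O | intermediate
11 | monomethyl itaconate (4-methoxy-2-methylidene-4-oxobutanoic acid) | C=C(CC(=O)OC)C(=O)O | starting material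
12 | methyl 3-(hydroxymethyl)but-3-enoate | C=C(CO)CC(=O)OC | intermediate
13 | methyl 3-(TBS-oxymethyl)but-3-enoate | C=C(CO[Si](C)(C)C(C)(C)C)CC(=O)OC | intermediate
14 | 3-(TBS-oxymethyl)-N-methoxy-N-methylbut-3-enamide | C=C(CO[Si](C)(C)C(C)(C)C)CC(=O)N(C)OC | intermediate
15 | 1-propynylmagnesium bromide | CC#C[Mg]Br | starting material
16 | 2-(TBS-oxymethyl)hept-1-en-5-yn-4-one | C=C(CO[Si](C)(C)C(C)(C)C)CC(=O)C#CC | intermediate
17 | (5Z)-2-(TBS-oxymethyl)-6-iodohepta-1,5-dien-4-one | C=C(CO[Si](C)(C)C(C)(C)C)CC(=O)/C=C(/C)I | intermediate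
18 | (E)-enol borinate of 17, O-bound to bis{[(1R,2R,5S)-2-isopropyl-5-methylcyclohexyl]methyl}boron (formed in the flask) | C=C(CO[Si](C)(C)C(C)(C)C)/C=C(/OB(C[C@H]1[C@@H](C(C)C)CC[C@H](C)C1)C[C@H]1[C@@H](C(C)C)CC[C@H](C)C1)\C=C(\C)I | intermediate
19 | methyl 3-[(2R,3S)-3-(TBDPS-oxymethyl)-3-{(2R,3R,5Z)-2-hydroxy-6-iodo-4-oxo-3-[3-(TBS-oxy)prop-1-en-2-yl]hept-5-en-1-yl}oxiran-2-yl]propanoate | C=C(CO[Si](C)(C)C(C)(C)C)[C@@H](C(=O)/C=C(/C)I)[C@H](O)C[C@@]1(CO[Si](c2ccccc2)(c2ccccc2)C(C)(C)C)O[C@@H]1CCC(=O)OC | intermediate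
20 | isobutyraldehyde (2-methylpropanal) | CC(C)C=O | starting material
21 | hemiacetal of 19 at O8 with isobutyraldehyde, held on samarium (neutral form; formed in the flask) | C=C(CO[Si](C)(C)C(C)(C)C)[C@@H](C(=O)/C=C(/C)I)[C@H](OC(O)C(C)C)C[C@@]1(CO[Si](c2ccccc2)(c2ccccc2)C(C)(C)C)O[C@@H]1CCC(=O)OC | intermediate
22 | methyl 3-[(2R,3S)-3-(TBDPS-oxymethyl)-3-{(2R,3S,4S,5Z)-4-hydroxy-6-iodo-2-(2-methylpropanoyloxy)-3-[3-(TBS-oxy)prop-1-en-2-yl]hept-5-en-1-yl}oxiran-2-yl]propanoate | C=C(CO[Si](C)(C)C(C)(C)C)[C@@H]([C@H](O)/C=C(/C)I)[C@H](OC(=O)C(C)C)C[C@@]1(CO[Si](c2ccccc2)(c2ccccc2)C(C)(C)C)O[C@@H]1CCC(=O)OC | intermediate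
23 | methyl 3-[(2R,3S)-3-(TBDPS-oxymethyl)-3-{(2R,3R,4S,5Z)-6-iodo-2-(2-methylpropanoyloxy)-3-[3-(TBS-oxy)prop-1-en-2-yl]-4-(TES-oxy)hept-5-en-1-yl}oxiran-2-yl]propanoate | C=C(CO[Si](C)(C)C(C)(C)C)[C@@H]([C@H](O[Si](CC)(CC)CC)/C=C(/C)I)[C@H](OC(=O)C(C)C)C[C@@]1(CO[Si](c2ccccc2)(c2ccccc2)C(C)(C)C)O[C@@H]1CCC(=O)OC | intermediate
24 | 3-[(2R,3S)-3-(TBDPS-oxymethyl)-3-{(2R,3R,4S,5Z)-6-iodo-2-(2-methylpropanoyloxy)-3-[3-(TBS-oxy)prop-1-en-2-yl]-4-(TES-oxy)hept-5-en-1-yl}oxiran-2-yl]propanoic acid (formed in the flask) | C=C(CO[Si](C)(C)C(C)(C)C)[C@@H]([C@H](O[Si](CC)(CC)CC)/C=C(/C)I)[C@H](OC(=O)C(C)C)C[C@@]1(CO[Si](c2ccccc2)(c2ccccc2)C(C)(C)C)O[C@@H]1CCC(=O)O | intermediate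
25 | 1,3-dioxo-1,3-dihydro-2H-isoindol-2-yl ester of acid 24 (key-step precursor) | C=C(CO[Si](C)(C)C(C)(C)C)[C@@H]([C@H](O[Si](CC)(CC)CC)/C=C(/C)I)[C@H](OC(=O)C(C)C)C[C@@]1(CO[Si](c2ccccc2)(c2ccccc2)C(C)(C)C)O[C@@H]1CCC(=O)ON1C(=O)c2ccccc2C1=O | intermediate
26 | (1R,4Z,6R,7R,8R,10S)-7-[3-(TBS-oxy)prop-1-en-2-yl]-10-(TBDPS-oxymethyl)-4-methyl-6-(TES-oxy)-11-oxabicyclo[8.1.0]undec-4-en-8-yl 2-methylpropanoate (key-step product) | C=C(CO[Si](C)(C)C(C)(C)C)[C@H]1[C@H](O[Si](CC)(CC)CC)/C=C(/C)CC[C@H]2O[C@]2(CO[Si](c3ccccc3)(c3ccccc3)C(C)(C)C)C[C@H]1OC(=O)C(C)C | intermediate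
27 | (1R,4Z,6R,7S,8R,10S)-10-(TBDPS-oxymethyl)-6-hydroxy-7-(3-hydroxyprop-1-en-2-yl)-4-methyl-11-oxabicyclo[8.1.0]undec-4-en-8-yl 2-methylpropanoate | C=C(CO)[C@H]1[C@H](O)/C=C(/C)CC[C@H]2O[C@]2(CO[Si](c3ccccc3)(c3ccccc3)C(C)(C)C)C[C@H]1OC(=O)C(C)C | intermediate
28 | (1R,4Z,6R,7S,8R,10S)-10-(TBDPS-oxymethyl)-6-hydroxy-4-methyl-7-(3-oxoprop-1-en-2-yl)-11-oxabicyclo[8.1.0]undec-4-en-8-yl 2-methylpropanoate (formed in the flask) | C=C(C=O)[C@H]1[C@H](O)/C=C(/C)CC[C@H]2O[C@]2(CO[Si](c3ccccc3)(c3ccccc3)C(C)(C)C)C[C@H]1OC(=O)C(C)C | intermediate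
29 | lactol: (1R,4Z,6R,7R,8R,10S)-1,10:6,12-diepoxy-12-hydroxy-14-(TBDPS-oxy)germacra-4,11(13)-dien-8-yl 2-methylpropanoate, both C12 epimers (formed in the flask) | C=C1C(O)O[C@@H]2/C=C(/C)CC[C@H]3O[C@]3(CO[Si](c4ccccc4)(c4ccccc4)C(C)(C)C)C[C@@H](OC(=O)C(C)C)[C@@H]12 | intermediate
30 | (1R,4Z,6R,7R,8R,10S)-1,10-epoxy-8-(2-methylpropanoyloxy)-14-(TBDPS-oxy)germacra-4,11(13)-dien-12,6-olide | C=C1C(=O)O[C@@H]2/C=C(/C)CC[C@H]3O[C@]3(CO[Si](c4ccccc4)(c4ccccc4)C(C)(C)C)C[C@@H](OC(=O)C(C)C)[C@@H]12 | intermediate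
31 | (1R,4Z,6R,7R,8R,10S)-1,10-epoxy-14-hydroxy-8-(2-methylpropanoyloxy)germacra-4,11(13)-dien-12,6-olide (CNP0247143.1) | C=C1C(=O)O[C@@H]2/C=C(/C)CC[C@H]3O[C@]3(CO)C[C@@H](OC(=O)C(C)C)[C@@H]12 | target

**Step count and risks**

Total step count: 18. Longest linear sequence: 13 steps (steps 1–5 or steps 6–10, then steps 11–18).

Steps most likely to fail:

1. Step 15 (ring closure). The primary C3 radical may abstract hydrogen or dimerise, or the alkenylnickel may be reduced to the alkene, before the two ends meet across ten atoms. The fallback uses known chemistry and sets out from 25. Light-driven decarboxylative borylation with bis(catecholato)diboron in N,N-dimethylacetamide gives the C3 catechol boronate F1, which is exchanged in the same flask with pinacol and Et3N to the pinacol boronate F2. Intramolecular B-alkyl Suzuki–Miyaura coupling of F2 [Pd(dppf)Cl2, Ag2O, K2CO3, THF, 65 °C, high dilution] then joins C3 to C4 with retention of the alkene geometry and comes back to the route at 26.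

2. Step 11 (aldol). The amine may add to the β-iodoenone and expel iodide, the dienolate may drift into conjugation, and the β,γ-epoxy aldehyde may eliminate before the C–C bond forms; facial control by the boron ligands may also be incomplete. The fallback postpones the iodide and sets out from 16 and 10. The ynone 16, which has no β-leaving group, is enolised with the same bromoborane to the enol borinate F3 and added to 10 to give the β-hydroxy ynone F4. Evans–Tishchenko reaction with 20, through the hemiacetal F5, gives the propargylic alcohol isobutyrate F6. Hydroxyl-directed ruthenium-catalysed trans-hydrosilylation ([Cp*Ru(MeCN)3]PF6, Et3SiH, CH2Cl2) places silicon on C4 cis to C6 in the vinylsilane F7, and iododesilylation with retention (N-iodosuccinimide, 2,6-lutidine, hexafluoropropan-2-ol, 0 °C) comes back to the route at 22.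

3. Step 14 (ester cleavage and activation). Hydroxide transfer may reach the C8 isobutyrate as well as the methyl ester, and the liberated γ,δ-epoxy acid may open its own epoxide to a lactone. The fallback gives up the selectivity and sets out from 23. Both esters are saponified with LiOH in aqueous THF/MeOH to the hydroxy acid F8, which is kept as its lithium salt. Re-acylation with isobutyric anhydride, 4-(dimethylamino)pyridine and pyridine restores the O8 isobutyrate and also forms the mixed anhydride F9, which aqueous NaHCO3 cleaves. This comes back to the route at acid 24, which goes straight into the esterification of step 14.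

Further compounds
F1 | step 15 | C3 catechol boronate: 25 with the CO2N-phthalimide group replaced by 1,3,2-benzodioxaborol-2-yl on C3 (formed in the flask) | C=C(CO[Si](C)(C)C(C)(C)C)[C@@H]([C@H](O[Si](CC)(CC)CC)/C=C(/C)I)[C@H](OC(=O)C(C)C)C[C@@]1(CO[Si](c2ccccc2)(c2ccccc2)C(C)(C)C)O[C@@H]1CCB1Oc2ccccc2O1
F2 | step 15 | C3 pinacol boronate: 25 with the CO2N-phthalimide group replaced by 4,4,5,5-tetramethyl-1,3,2-dioxaborolan-2-yl on C3 | C=C(CO[Si](C)(C)C(C)(C)C)[C@@H]([C@H](O[Si](CC)(CC)CC)/C=C(/C)I)[C@H](OC(=O)C(C)C)C[C@@]1(CO[Si](c2ccccc2)(c2ccccc2)C(C)(C)C)O[C@@H]1CCB1OC(C)(C)C(C)(C)O1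
F3 | step 11 | (E)-enol borinate of ynone 16 with the same boron ligands (formed in the flask) | C=C(CO[Si](C)(C)C(C)(C)C)/C=C(/OB(C[C@H]1[C@@H](C(C)C)CC[C@H](C)C1)C[C@H]1[C@@H](C(C)C)CC[C@H](C)C1)C#CC
F4 | step 11 | (7R,8R)-anti β-hydroxy ynone: 19 with the C6 ketone bearing a prop-1-ynyl group in place of the Z-iodopropenyl group | C=C(CO[Si](C)(C)C(C)(C)C)[C@@H](C(=O)C#CC)[C@H](O)C[C@@]1(CO[Si](c2ccccc2)(c2ccccc2)C(C)(C)C)O[C@@H]1CCC(=O)OC
F5 | step 11 | hemiacetal of F4 at O8 with isobutyraldehyde (formed in the flask) | C=C(CO[Si](C)(C)C(C)(C)C)[C@@H](C(=O)C#CC)[C@H](OC(O)C(C)C)C[C@@]1(CO[Si](c2ccccc2)(c2ccccc2)C(C)(C)C)O[C@@H]1CCC(=O)OC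
F6 | step 11 | propargylic alcohol isobutyrate: 22 with a C4≡C5 alkyne in place of the Z-iodoalkene | C=C(CO[Si](C)(C)C(C)(C)C)[C@@H]([C@H](O)C#CC)[C@H](OC(=O)C(C)C)C[C@@]1(CO[Si](c2ccccc2)(c2ccccc2)C(C)(C)C)O[C@@H]1CCC(=O)OC
F7 | step 11 | Z-vinylsilane: 22 with triethylsilyl in place of iodine on C4 | C=C(CO[Si](C)(C)C(C)(C)C)[C@@H]([C@H](O)/C=C(/C)[Si](CC)(CC)CC)[C@H](OC(=O)C(C)C)C[C@@]1(CO[Si](c2ccccc2)(c2ccccc2)C(C)(C)C)O[C@@H]1CCC(=O)OC
F8 | step 14 | hydroxy acid: 24 with a free C8 hydroxyl in place of the isobutyrate | C=C(CO[Si](C)(C)C(C)(C)C)[C@@H]([C@H](O[Si](CC)(CC)CC)/C=C(/C)I)[C@H](O)C[C@@]1(CO[Si](c2ccccc2)(c2ccccc2)C(C)(C)C)O[C@@H]1CCC(=O)O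
F9 | step 14 | mixed anhydride of acid 24 with 2-methylpropanoic acid (formed in the flask) | C=C(CO[Si](C)(C)C(C)(C)C)[C@@H]([C@H](O[Si](CC)(CC)CC)/C=C(/C)I)[C@H](OC(=O)C(C)C)C[C@@]1(CO[Si](c2ccccc2)(c2ccccc2)C(C)(C)C)O[C@@H]1CCC(=O)OC(=O)C(C)C
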